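**Retrosynthetic overview** (numbering: ring C-1' allyl, C-2' CH, C-3' quaternary OMe, C-4' OMe, C-5' CH, C-6' C=O; chain C-8 CHMe, C-7 CHOAc/aryl)
- Feature: in the cyclohexadienone ring the run O–C-3'–C-4'(OMe)=C-5'–C-6'(=O) is a 4-methoxybutenolide (methyl tetronate) whose ring oxygen already sits on the quaternary C-3'.
- The C-1' allyl group comes from a C-1' formyl group (vinyl addition, then palladium–formate hydrogenolysis of the allylic carbonate).
- The six-membered ring comes from a [4+2] reaction of the tetronate-derived 2-silyloxy-4-methoxyfuran with propynal (bonds C-3'–C-2' and C-6'–C-1'), followed by opening of the oxygen bridge at C-6'.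
- The furan comes from a 5-alkyl methyl tetronate, made from an aldehyde and methyl propiolate; C-7 and C-8 come from an Evans syn aldol of veratraldehyde.
- Ring order: veratryl ring bought, furanone ring (step 6), carbocycle (step 9).

Key step: step 9

Assumptions: propynal is made fresh from propargyl alcohol because it does not store. Carbinol centres that later become sp2 or CH2 are carried as epimer mixtures. O-7 stays a TBS ether through the cycloaddition, so that no ionisable benzylic acetate meets TBSOTf and no acyl shift to the C-3' alkoxide can occur, and is exchanged for acetate at the end.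

**Step 1**
Reactants: 1 (R)-4-benzyl-3-propionyloxazolidin-2-one; 2 veratraldehyde
Product: 4 (R)-4-benzyl-3-[(2R,3R)-3-(3,4-dimethoxyphenyl)-3-hydroxy-2-methylpropanoyl]oxazolidin-2-one, via dibutylboron Z-enolate 3 (not isolated)
Conditions: n-Bu2BOTf, i-Pr2NEt, CH2Cl2, 0 °C; then 2, −78 → 0 °C; pH 7 buffer, MeOH, 30% H2O2, 0 °C
Reagents that add atoms: none
Why: Evans syn aldol, in which the (Z)-boron enolate reacts through a chair Zimmerman–Traxler transition state on the face away from the benzyl group, so that C-8 and C-7 are set together as the (2R,3R) syn adduct.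

**Step 2**
Reactants: 4 aldol adduct
Product: 5 (R)-4-benzyl-3-[(2R,3R)-3-(tert-butyldimethylsilyloxy)-3-(3,4-dimethoxyphenyl)-2-methylpropanoyl]oxazolidin-2-one
Conditions: TBSOTf, 2,6-lutidine, CH2Cl2, 0 °C
Reagents that add atoms: tert-butyldimethylsilyl triflate, CC(C)(C)[Si](C)(C)OS(=O)(=O)C(F)(F)F
Why: silylation of the secondary benzylic alcohol with a silyl triflate and a hindered base is fast and non-basic enough to avoid retro-aldol cleavage.

**Step 3**
Reactants: 5 silyl ether
Product: 6 (2S,3R)-3-(tert-butyldimethylsilyloxy)-3-(3,4-dimethoxyphenyl)-2-methylpropan-1-ol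
Conditions: LiBH4, MeOH (1 equiv), THF, 0 °C; aq. NH4Cl
Reagents that add atoms: none
Why: reductive removal of the oxazolidinone with LiBH4 attacks only the exocyclic imide carbonyl and leaves the silyl ether and both stereocentres untouched.

**Step 4**
Reactants: 6 primary alcohol
Product: 7 (2R,3R)-3-(tert-butyldimethylsilyloxy)-3-(3,4-dimethoxyphenyl)-2-methylpropanal
Conditions: Dess–Martin periodinane, CH2Cl2, 0 °C → rt; used at once
Reagents that add atoms: none
Why: Dess–Martin oxidation is mild enough to give the alpha-methyl aldehyde without epimerisation at C-8 when the product is used directly.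

**Step 5**
Reactants: 7 aldehyde; 8 methyl propiolate
Product: 10 methyl (5S,6R)-6-(tert-butyldimethylsilyloxy)-6-(3,4-dimethoxyphenyl)-4-hydroxy-5-methylhex-2-ynoate (C-4 epimers), via methyl 3-lithiopropiolate 9 (not isolated)
Conditions: 8, LiN(i-Pr)2, THF, −78 °C; then 7, −78 °C; AcOH quench at −78 °C
Reagents that add atoms: none
Why: 1,2-addition of a lithium acetylide to an aldehyde, in which the new carbinol centre (the future C-3') may form as a mixture because it becomes sp2 in step 7.

**Step 6**
Reactants: 10 gamma-hydroxy ynoate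
Product: 11 5-[(1R,2S)-1-(tert-butyldimethylsilyloxy)-1-(3,4-dimethoxyphenyl)propan-2-yl]-4-methoxyfuran-2(5H)-one (C-5 epimers)
Conditions: NaOMe (0.3 equiv), MeOH, 0 °C → rt
Reagents that add atoms: methanol (delivered as NaOMe/MeOH), CO
Why: conjugate addition of methoxide to the ynoate and lactonisation of the gamma-hydroxy beta-methoxy enoate is the standard methyl tetronate synthesis and fixes the methoxy group on C-4'.

**Step 7**
Reactants: 11 methyl tetronate
Product: 12 tert-butyl{[5-[(1R,2R)-1-(tert-butyldimethylsilyloxy)-1-(3,4-dimethoxyphenyl)propan-2-yl]-4-methoxyfuran-2-yl]oxy}dimethylsilane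
Conditions: TBSOTf, Et3N, CH2Cl2, 0 °C; pentane extraction, used without chromatography
Reagents that add atoms: tert-butyldimethylsilyl triflate, CC(C)(C)[Si](C)(C)OS(=O)(=O)C(F)(F)F
Why: soft enolisation and O-silylation of a butenolide at its gamma-hydrogen (C-3') gives the aromatic 2-silyloxyfuran and merges both C-3' epimers into one compound.

**Step 8**
Reactants: 13 propargyl alcohol
Product: 14 propynal
Conditions: CrO3, H2SO4, H2O, 2–10 °C, reduced pressure, product distilled into cold traps and redistilled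
Reagents that add atoms: none
Why: chromic acid oxidation of the primary propargylic alcohol, with the volatile aldehyde removed as it forms, is the classical preparation of propynal.

**Step 9**
Reactants: 12 silyloxyfuran; 14 propynal
Product: 16 (3R)-3-[(1R,2R)-1-(tert-butyldimethylsilyloxy)-1-(3,4-dimethoxyphenyl)propan-2-yl]-3-hydroxy-4-methoxy-6-oxocyclohexa-1,4-diene-1-carbaldehyde, via bridged silyl ketal adduct 15 (not isolated)
Conditions: 12 added to 14 (3 equiv), CH2Cl2, −78 → 0 °C, no Lewis acid; then Et3N·3HF, THF, −20 → 0 °C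
Reagents that add atoms: none
Why: Proposed new method: the electron-rich 2-silyloxy-4-methoxyfuran 12 and the electron-poor alkyne of 14 combine in a normal-demand [4+2] cycloaddition (concerted but asynchronous, or Michael addition followed by collapse of the allenolate onto the silyloxy oxocarbenium ion), C-3' bonding to the unsubstituted alkyne carbon (C-2') and the formyl-bearing carbon (C-1') to C-6'; fluoride then attacks silicon of the bridgehead silyl ketal in 15, C-6' becomes the ketone and the C-6'–O bridge bond breaks, leaving the bridge oxygen as the hydroxyl on C-3'. The closest known reaction type is the Diels–Alder or Mukaiyama–Michael reaction of 2-silyloxyfurans with acetylenic esters, whose bridged adducts open to para-oxygenated arenes; here aromatisation is blocked because C-3' is quaternary. The six-membered carbocycle is closed by the intermolecular [4+2] cycloaddition (bonds C-3'–C-2' and C-6'–C-1'), the 7-oxa bridge being only a temporary second ring. The new stereocentre C-3' is controlled by C-8: allylic 1,3-strain holds the C-8 hydrogen in the furan plane beside the C-4' methoxy group, so the dienophile adds to the face carrying the C-8 methyl group, anti to the CH(OTBS)aryl group, which gives the 3'R configuration. The step needs regioselectivity (secured by the donor pattern, which puts the largest HOMO coefficient on C-3', and by the polarisation of the ynal), chemoselectivity for the alkyne over the formyl group (no Lewis acid) and pi-facial selectivity (secured by the C-8 stereocentre).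

**Step 10**
Reactants: 16 formyl quinol
Product: 17 (3R)-3-[(1R,2R)-1-(tert-butyldimethylsilyloxy)-1-(3,4-dimethoxyphenyl)propan-2-yl]-3,4-dimethoxy-6-oxocyclohexa-1,4-diene-1-carbaldehyde
Conditions: MeOTf, 2,6-di-tert-butyl-4-methylpyridine, CH2Cl2, rt
Reagents that add atoms: methyl triflate, COS(=O)(=O)C(F)(F)F
Why: O-alkylation of a hindered tertiary alcohol with methyl triflate and a non-nucleophilic pyridine base is neutral enough for the aldehyde and dienone and does not touch C-3'.

**Step 11**
Reactants: 17 formyl dienone methyl ether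
Product: 19 1-[(3R)-3-[(1R,2R)-1-(tert-butyldimethylsilyloxy)-1-(3,4-dimethoxyphenyl)propan-2-yl]-3,4-dimethoxy-6-oxocyclohexa-1,4-dien-1-yl]allyl methyl carbonate (carbinol epimers), via bromomagnesium alkoxide 18 (not isolated)
Conditions: CH2=CHMgBr (1.1 equiv), THF, −78 °C; then ClCO2Me, −78 → 0 °C
Reagents that add atoms: vinylmagnesium bromide, C=C[Mg]Br; methyl chloroformate, COC(=O)Cl
Why: Grignard 1,2-addition to the aldehyde, the most electrophilic carbonyl (C-2' is shielded by the quaternary C-3' and the C-6' ketone is a vinylogous ester), followed by trapping of the alkoxide as the carbonate; the new carbinol centre is removed in step 12.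

**Step 12**
Reactants: 19 allylic carbonate
Product: 20 (4R)-2-allyl-4-[(1R,2R)-1-(tert-butyldimethylsilyloxy)-1-(3,4-dimethoxyphenyl)propan-2-yl]-4,5-dimethoxycyclohexa-2,5-dien-1-one
Conditions: Pd2(dba)3·CHCl3 (2.5 mol %), n-Bu3P (5 mol %), HCO2H, Et3N, THF, rt → 40 °C
Reagents that add atoms: none
Why: palladium-catalysed formate hydrogenolysis of an allylic carbonate, in which zerovalent palladium ionises the carbonate and the formate ligand delivers hydride to the more substituted allyl terminus, so the double bond stays terminal.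

**Step 13**
Reactants: 20 silyl ether
Product: 21 (4R)-2-allyl-4-[(1R,2R)-1-(3,4-dimethoxyphenyl)-1-hydroxypropan-2-yl]-4,5-dimethoxycyclohexa-2,5-dien-1-one
Conditions: HF·pyridine, excess pyridine, THF, 0 °C → rt
Reagents that add atoms: none
Why: buffered fluoride desilylation cleaves the Si–O bond only, so C-7 keeps its configuration, and the low acidity limits addition of the freed hydroxyl to the dienone.

**Step 14**
Reactants: 21 benzylic alcohol
Product: 22 (4R)-4-[(1R,2R)-1-acetoxy-1-(3,4-dimethoxyphenyl)propan-2-yl]-2-allyl-4,5-dimethoxycyclohexa-2,5-dien-1-one (target)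
Conditions: Ac2O, pyridine, DMAP (cat.), CH2Cl2, 0 °C
Reagents that add atoms: acetic anhydride, CC(=O)OC(C)=O
Why: DMAP-catalysed acylation of the secondary alcohol is fast at 0 °C and does not affect the dienone or any stereocentre.

**Compound list**
1 | (R)-4-benzyl-3-propionyloxazolidin-2-one | CCC(=O)N1[C@H](Cc2ccccc2)COC1=O | starting material
2 | veratraldehyde (3,4-dimethoxybenzaldehyde) | COc1ccc(C=O)cc1OC | starting material
3 | dibutylboron (Z)-enolate of 1 | C/C=C(\OB(CCCC)CCCC)N1[C@H](Cc2ccccc2)COC1=O | intermediate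
4 | (R)-4-benzyl-3-[(2R,3R)-3-(3,4-dimethoxyphenyl)-3-hydroxy-2-methylpropanoyl]oxazolidin-2-one | O=C([C@H](C)[C@@H](O)c1ccc(OC)c(OC)c1)N1[C@H](Cc2ccccc2)COC1=O | intermediate
5 | 3-O-TBS ether of 4 | O=C([C@H](C)[C@@H](O[Si](C)(C)C(C)(C)C)c1ccc(OC)c(OC)c1)N1[C@H](Cc2ccccc2)COC1=O | intermediate
6 | (2S,3R)-3-(tert-butyldimethylsilyloxy)-3-(3,4-dimethoxyphenyl)-2-methylpropan-1-ol | OC[C@H](C)[C@@H](O[Si](C)(C)C(C)(C)C)c1ccc(OC)c(OC)c1 | intermediate
7 | (2R,3R)-3-(tert-butyldimethylsilyloxy)-3-(3,4-dimethoxyphenyl)-2-methylpropanal | O=C[C@H](C)[C@@H](O[Si](C)(C)C(C)(C)C)c1ccc(OC)c(OC)c1 | intermediate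
8 | methyl propiolate | C#CC(=O)OC | starting material
9 | methyl 3-lithiopropiolate | [Li]C#CC(=O)OC | intermediate
10 | methyl (5S,6R)-6-(tert-butyldimethylsilyloxy)-6-(3,4-dimethoxyphenyl)-4-hydroxy-5-methylhex-2-ynoate, C-4 epimers | COC(=O)C#CC(O)[C@H](C)[C@@H](O[Si](C)(C)C(C)(C)C)c1ccc(OC)c(OC)c1 | intermediate
11 | 5-[(1R,2S)-1-(tert-butyldimethylsilyloxy)-1-(3,4-dimethoxyphenyl)propan-2-yl]-4-methoxyfuran-2(5H)-one, C-5 epimers | COC1=CC(=O)OC1[C@H](C)[C@@H](O[Si](C)(C)C(C)(C)C)c2ccc(OC)c(OC)c2 | intermediate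
12 | 2-(tert-butyldimethylsilyloxy)-4-methoxy-5-[(1R,2R)-1-(tert-butyldimethylsilyloxy)-1-(3,4-dimethoxyphenyl)propan-2-yl]furan | COc1cc(O[Si](C)(C)C(C)(C)C)oc1[C@H](C)[C@@H](O[Si](C)(C)C(C)(C)C)c2ccc(OC)c(OC)c2 | intermediate
13 | propargyl alcohol | C#CCO | starting material
14 | propynal | C#CC=O | intermediate
15 | 7-oxabicyclo[2.2.1]hepta-2,5-diene adduct: bridgehead C-6' with OTBS, bridgehead C-3' with the side chain (bridge oxygen on the face anti to C-7), C-1' formyl, C-4' methoxy | O=CC1=C[C@]2([C@H](C)[C@@H](O[Si](C)(C)C(C)(C)C)c3ccc(OC)c(OC)c3)O[C@@]1(O[Si](C)(C)C(C)(C)C)C=C2OC | intermediate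
16 | (3R)-3-[(1R,2R)-1-(tert-butyldimethylsilyloxy)-1-(3,4-dimethoxyphenyl)propan-2-yl]-3-hydroxy-4-methoxy-6-oxocyclohexa-1,4-diene-1-carbaldehyde | O=CC1=C[C@@](O)([C@H](C)[C@@H](O[Si](C)(C)C(C)(C)C)c2ccc(OC)c(OC)c2)C(OC)=CC1=O | intermediate
17 | (3R)-3-[(1R,2R)-1-(tert-butyldimethylsilyloxy)-1-(3,4-dimethoxyphenyl)propan-2-yl]-3,4-dimethoxy-6-oxocyclohexa-1,4-diene-1-carbaldehyde | O=CC1=C[C@@](OC)([C@H](C)[C@@H](O[Si](C)(C)C(C)(C)C)c2ccc(OC)c(OC)c2)C(OC)=CC1=O | intermediate
18 | bromomagnesium alkoxide of the vinyl carbinol from 17, carbinol epimers | C=CC(O[Mg]Br)C1=C[C@@](OC)([C@H](C)[C@@H](O[Si](C)(C)C(C)(C)C)c2ccc(OC)c(OC)c2)C(OC)=CC1=O | intermediate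
19 | methyl carbonate of the vinyl carbinol from 17, carbinol epimers | C=CC(OC(=O)OC)C1=C[C@@](OC)([C@H](C)[C@@H](O[Si](C)(C)C(C)(C)C)c2ccc(OC)c(OC)c2)C(OC)=CC1=O | intermediate
20 | (4R)-2-allyl-4-[(1R,2R)-1-(tert-butyldimethylsilyloxy)-1-(3,4-dimethoxyphenyl)propan-2-yl]-4,5-dimethoxycyclohexa-2,5-dien-1-one | C=CCC1=C[C@@](OC)([C@H](C)[C@@H](O[Si](C)(C)C(C)(C)C)c2ccc(OC)c(OC)c2)C(OC)=CC1=O | intermediate
21 | (4R)-2-allyl-4-[(1R,2R)-1-(3,4-dimethoxyphenyl)-1-hydroxypropan-2-yl]-4,5-dimethoxycyclohexa-2,5-dien-1-one | C=CCC1=C[C@@](OC)([C@H](C)[C@@H](O)c2ccc(OC)c(OC)c2)C(OC)=CC1=O | intermediate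
22 | (4R)-4-[(1R,2R)-1-acetoxy-1-(3,4-dimethoxyphenyl)propan-2-yl]-2-allyl-4,5-dimethoxycyclohexa-2,5-dien-1-one (CNP0159267.1) | C=CCC1=C[C@@](OC)([C@H](C)[C@@H](OC(C)=O)c2ccc(OC)c(OC)c2)C(OC)=CC1=O | target

**Step count**
Total: 14 steps. Longest linear sequence: 13 steps (steps 1–7 and 9–14); step 8 is a one-step side branch.

**Steps most likely to fail**

1. Step 9. The cycloaddition may be diverted to an open-chain vinylogous Michael adduct (silyl transfer to the allenolate instead of ring closure) or to addition at the formyl group, and facial discrimination between the C-8 methyl and the C-7 unit may be modest.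
Fallback (known reactions, from 12, back at 20): the two bonds are made one at a time. Aqueous formaldehyde with catalytic Yb(OTf)3 in THF/H2O (vinylogous Mukaiyama aldol at C-3', same face selection by C-8) should give the C-3' hydroxymethyl butenolide F1. But-3-enylmagnesium bromide (2.2 equiv, CeCl3, THF, −78 °C) should add once to the lactone carbonyl to give the lactol F2. Oxidation of the primary alcohol (TEMPO, PhI(OAc)2, CH2Cl2) should give the lactol aldehyde F3. K2CO3 in MeOH should open the hemiketal and close the ring by intramolecular aldol condensation between C-1' and the non-enolisable C-2' aldehyde, giving the 3'-hydroxy-1'-allyl dienone F4. Methylation of the tertiary alcohol (NaH, MeI, THF, 0 °C) then gives 20, so steps 10–12 are not needed.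

2. Step 12. Hydride may be delivered to the wrong allyl terminus, or the phosphine may attack C-2' in an SN2' sense, giving conjugated or exocyclic diene isomers instead of the terminal allyl group.
Fallback (from 17, back at 20; replaces steps 11 and 12): Luche reduction of the aldehyde (NaBH4, CeCl3·7H2O, MeOH, −78 °C) gives the primary allylic alcohol F5. ClCO2Me and pyridine in CH2Cl2 give the primary allylic carbonate F6. Stille coupling with tributyl(vinyl)stannane (Pd2(dba)3, LiCl, DMF) joins the vinyl group to the unhindered CH2 terminus of the pi-allyl complex and gives 20.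

3. Step 10. Alkylation of the hindered tertiary hydroxyl may be slow, with competing O-methylation of the vinylogous ester carbonyl and decay of the electrophilic formyl dienone.
Fallback (from 16, back at 19): the methylation is moved behind the vinyl addition. CH2=CHMgBr (2.2 equiv, the first equivalent deprotonating the tertiary hydroxyl), THF, −78 °C, then ClCO2Me (1.0 equiv) to acylate the less hindered secondary alkoxide gives the 3'-hydroxy carbonate F7. Purdie methylation of this aldehyde-free substrate (Ag2O, MeI, 4 Å sieves, CH2Cl2) gives 19.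

**Further compounds**
F1 | step 9 | 5-(hydroxymethyl)-4-methoxy-5-[(1R,2R)-1-(tert-butyldimethylsilyloxy)-1-(3,4-dimethoxyphenyl)propan-2-yl]furan-2(5H)-one, C-3' configured as in 16 | COC1=CC(=O)O[C@]1(CO)[C@H](C)[C@@H](O[Si](C)(C)C(C)(C)C)c2ccc(OC)c(OC)c2
F2 | step 9 | 2-(but-3-enyl)-2-hydroxy-5-(hydroxymethyl)-4-methoxy-2,5-dihydrofuran bearing the same side chain at C-5, lactol epimers | C=CCCC1(O)C=C(OC)[C@@](CO)([C@H](C)[C@@H](O[Si](C)(C)C(C)(C)C)c2ccc(OC)c(OC)c2)O1
F3 | step 9 | 5-(but-3-enyl)-5-hydroxy-3-methoxy-2,5-dihydrofuran-2-carbaldehyde bearing the same side chain at C-2, lactol epimers | C=CCCC1(O)C=C(OC)[C@@](C=O)([C@H](C)[C@@H](O[Si](C)(C)C(C)(C)C)c2ccc(OC)c(OC)c2)O1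
F4 | step 9 | (4R)-2-allyl-4-[(1R,2R)-1-(tert-butyldimethylsilyloxy)-1-(3,4-dimethoxyphenyl)propan-2-yl]-4-hydroxy-5-methoxycyclohexa-2,5-dien-1-one | C=CCC1=C[C@@](O)([C@H](C)[C@@H](O[Si](C)(C)C(C)(C)C)c2ccc(OC)c(OC)c2)C(OC)=CC1=O
F5 | step 12 | (4R)-2-(hydroxymethyl)-4-[(1R,2R)-1-(tert-butyldimethylsilyloxy)-1-(3,4-dimethoxyphenyl)propan-2-yl]-4,5-dimethoxycyclohexa-2,5-dien-1-one | OCC1=C[C@@](OC)([C@H](C)[C@@H](O[Si](C)(C)C(C)(C)C)c2ccc(OC)c(OC)c2)C(OC)=CC1=O
F6 | step 12 | methyl carbonate of F5 | COC(=O)OCC1=C[C@@](OC)([C@H](C)[C@@H](O[Si](C)(C)C(C)(C)C)c2ccc(OC)c(OC)c2)C(OC)=CC1=O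
F7 | step 10 | 3'-hydroxy analogue of 19 (methyl carbonate of the vinyl carbinol, tertiary hydroxyl free), carbinol epimers | C=CC(OC(=O)OC)C1=C[C@@](O)([C@H](C)[C@@H](O[Si](C)(C)C(C)(C)C)c2ccc(OC)c(OC)c2)C(OC)=CC1=O
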